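The tetrahydrofuran (O1–C2–C3–C4–C5) is cut at C4–C5 because C5 is an isolated methylene flanked only by O1 and the alkene carbon C4. A Lewis acid converts a formaldehyde acetal on O1 into the O1=C5H2 oxocarbenium ion, which is captured by the silicon-bearing C4 of a vinylsilane. One operation closes the ring, forms C4–C5 and hands the vinylsilane geometry on to the exocyclic C4=C7′ alkene (E). The precursor is an open-chain (2R,3S) anti benzylic MEM ether carrying a C4 trimethylsilyl alkene with silicon cis to the C7′ hydrogen, a C9 silyl ether and two silyl-protected guaiacyl rings; both stereocentres come from a chiral allenylzinc addition.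

Key step: step 11

Remarks before the steps:
- Labels: ring atoms are O1, C2 (aryl), C3 (bearing C9H2O), C4 (=C7′H–aryl), C5H2; open-chain intermediates keep these labels. Ar = 3-methoxy-4-[(triisopropylsilyl)oxy]phenyl, TBS = tert-butyldimethylsilyl, TIPS = triisopropylsilyl, MEM = (2-methoxyethoxy)methyl.
- Design of the precursor: the acetal is carried as a MEM ether, not a simple methoxymethyl ether. SnCl4 is chelated by the two outer oxygens, so the acetal should ionise only toward O1=C5H2+ and the Lewis acid is kept away from the benzylic O1. The phenols are TIPS ethers (robust to MeLi, SnCl4 and weak acid) and O9 is a TBS ether.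
- Assumption: the (S,S)-Ru catalyst in step 5 reduces the ynone with the spatial sense known for methyl ynones, which corresponds to the (R) descriptor here.

Step 1
Reactants: 1 vanillin
Product: 2 3-methoxy-4-[(triisopropylsilyl)oxy]benzaldehyde (ArCHO)
Conditions: TIPSCl, imidazole, DMF, rt
Reagents that add atoms: triisopropylsilyl chloride, CC(C)[Si](Cl)(C(C)C)C(C)C
Why: Imidazole-mediated O-silylation of the phenol (silyl ether formation); the aryl TIPS ether should survive organolithium, Lewis-acid and weakly acidic steps and is removed by fluoride at the end.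

Step 2
Reactants: 2 3-methoxy-4-[(triisopropylsilyl)oxy]benzaldehyde
Product: 3 [4-(2,2-dibromoethenyl)-2-methoxyphenoxy]tri(propan-2-yl)silane (ArCH=CBr2)
Conditions: CBr4, PPh3, CH2Cl2, 0 °C
Reagents that add atoms: carbon tetrabromide, BrC(Br)(Br)Br
Why: Corey–Fuchs dibromo-olefination (Wittig reaction of Ph3P=CBr2) of a non-enolisable aromatic aldehyde, which adds the future C4 as the CBr2 carbon.

Step 3
Reactants: 3 [4-(2,2-dibromoethenyl)-2-methoxyphenoxy]tri(propan-2-yl)silane; 4 (tert-butyldimethylsilyloxy)acetaldehyde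
Product: 6 rac-1-[(tert-butyldimethylsilyl)oxy]-4-Ar-but-3-yn-2-ol, via lithium arylacetylide 5 (not isolated)
Conditions: n-BuLi (2.1 equiv), THF, −78 °C; then 4, −78 → 0 °C; aq NH4Cl
Reagents that add atoms: none
Why: Second stage of the Corey–Fuchs alkyne synthesis (Br/Li exchange, Fritsch–Buttenberg–Wiechell rearrangement, deprotonation) gives the lithium acetylide, whose 1,2-addition to the aldehyde forms C3–C4; the new carbinol centre is racemic here and is set in step 5.

Step 4
Reactants: 6 rac-1-[(tert-butyldimethylsilyl)oxy]-4-Ar-but-3-yn-2-ol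
Product: 7 1-[(tert-butyldimethylsilyl)oxy]-4-Ar-but-3-yn-2-one
Conditions: Dess–Martin periodinane, NaHCO3, CH2Cl2, 0 °C → rt
Reagents that add atoms: none
Why: Dess–Martin oxidation of a secondary propargylic alcohol under buffered, non-acidic conditions that leave both silyl ethers intact.

Step 5
Reactants: 7 1-[(tert-butyldimethylsilyl)oxy]-4-Ar-but-3-yn-2-one
Product: 8 (2R)-1-[(tert-butyldimethylsilyl)oxy]-4-Ar-but-3-yn-2-ol
Conditions: Ru[(S,S)-TsDPEN](p-cymene) (2 mol %), i-PrOH, rt
Reagents that add atoms: none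
Why: Noyori asymmetric transfer hydrogenation of an ynone, in which the alkyne is the π-directing group, so the (S,S)-catalyst should deliver hydride to the face giving the (2R)-carbinol (the descriptor is R because CH2OSi outranks the alkyne).

Step 6
Reactants: 8 (2R)-1-[(tert-butyldimethylsilyl)oxy]-4-Ar-but-3-yn-2-ol
Product: 9 (2R)-1-[(tert-butyldimethylsilyl)oxy]-4-Ar-but-3-yn-2-yl methanesulfonate
Conditions: MsCl, Et3N, CH2Cl2, −40 → 0 °C; crude product used directly
Reagents that add atoms: methanesulfonyl chloride, CS(=O)(=O)Cl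
Why: Mesylation at oxygen (sulfonate ester formation) retains the C3 configuration; the crude mesylate is used at once because an aryl-conjugated propargylic sulfonate is prone to ionise.

Step 7
Reactants: 9 (2R)-1-[(tert-butyldimethylsilyl)oxy]-4-Ar-but-3-yn-2-yl methanesulfonate; 2 3-methoxy-4-[(triisopropylsilyl)oxy]benzaldehyde
Product: 11 (1R,2S)-1,4-di-Ar-2-{[(tert-butyldimethylsilyl)oxy]methyl}but-3-yn-1-ol (anti), via allenylzinc 10 (not isolated)
Conditions: Pd(OAc)2 (5 mol %), PPh3 (5 mol %), Et2Zn (3 equiv), THF, −78 → −20 °C; aq NH4Cl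
Reagents that add atoms: none
Why: Marshall propargylation: Pd(0) opens the (R)-mesylate by anti SN2′ attack, Pd→Zn exchange goes with retention and the (M)-allenylzinc adds to the aldehyde through a cyclic six-membered SE2′ transition state, so C3 (S) is set by chirality transfer from the mesylate (net inversion) and C2 (R) by the aldehyde aryl lying anti to the CH2OTBS terminus, which gives the anti adduct.

Step 8
Reactants: 11 (1R,2S)-1,4-di-Ar-2-{[(tert-butyldimethylsilyl)oxy]methyl}but-3-yn-1-ol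
Product: 13 (3E,4S,5R)-5-Ar-3-[(Ar)methylidene]-4-{[(tert-butyldimethylsilyl)oxy]methyl}-2,2-dimethyl-1,2-oxasilolane, via dimethylsilyl ether 12 (not isolated)
Conditions: (HMe2Si)2NH, neat, rt → 50 °C, then evaporate; Pt(dvds) (0.5 mol %), THF, rt
Reagents that add atoms: 1,1,3,3-tetramethyldisilazane, C[SiH](C)N[SiH](C)C
Why: O-Silylation with the disilazane followed by platinum-catalysed intramolecular (tethered) alkyne hydrosilylation: the O–SiMe2–H tether enforces 5-exo-dig delivery of silicon to C4 and syn addition places H on C7′ cis to silicon, which fixes the alkene geometry handed on in step 11; C2 and C3 are not touched.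

Step 9
Reactants: 13 (3E,4S,5R)-5-Ar-3-[(Ar)methylidene]-4-{[(tert-butyldimethylsilyl)oxy]methyl}-2,2-dimethyl-1,2-oxasilolane
Product: 14 (1R,2S,3E)-1,4-di-Ar-2-{[(tert-butyldimethylsilyl)oxy]methyl}-3-(trimethylsilyl)but-3-en-1-ol
Conditions: MeLi (2.5 equiv), THF, −78 → 0 °C; aq NH4Cl
Reagents that add atoms: methyllithium, [Li]C
Why: Nucleophilic substitution at silicon: methyllithium opens the strained cyclic alkoxysilane by Si–O cleavage, giving the C4 trimethylsilyl alkene and free O1–H without change in alkene geometry or at C2/C3, while the hindered TIPS and TBS ethers should not react at low temperature.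

Step 10
Reactants: 14 (1R,2S,3E)-1,4-di-Ar-2-{[(tert-butyldimethylsilyl)oxy]methyl}-3-(trimethylsilyl)but-3-en-1-ol
Product: 15 (1R,2S,3E)-1,4-di-Ar-2-{[(tert-butyldimethylsilyl)oxy]methyl}-1-[(2-methoxyethoxy)methoxy]-3-(trimethylsilyl)but-3-ene (key-step precursor)
Conditions: MEMCl, i-Pr2NEt, CH2Cl2, 0 °C → 40 °C
Reagents that add atoms: 2-methoxyethoxymethyl chloride, COCCOCCl
Why: Williamson-type O-alkylation of the secondary alcohol with a reactive α-chloro ether (MEM ether formation) under amine base, which installs C5 at the formaldehyde-acetal oxidation level.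

Step 11
Reactants: 15 (1R,2S,3E)-1,4-di-Ar-2-{[(tert-butyldimethylsilyl)oxy]methyl}-1-[(2-methoxyethoxy)methoxy]-3-(trimethylsilyl)but-3-ene
Product: 17 tert-butyl{[(2R,3S,4E)-2-Ar-4-[(Ar)methylidene]oxolan-3-yl]methoxy}dimethylsilane (key-step product), via oxocarbenium ion 16 (not isolated)
Conditions: SnCl4 (2.2 equiv), 2,6-di-tert-butyl-4-methylpyridine (0.3 equiv), CH2Cl2, −78 → −40 °C; cold quench with Et3N then aq NaHCO3
Reagents that add atoms: none
Why: SnCl4, chelated by the two outer MEM oxygens, expels 2-methoxyethoxide and leaves the O1=C5H2 oxocarbenium ion 16; the vinylsilane π bond attacks C5 through its silicon-bearing carbon C4, giving a C7′ cation that is both benzylic and β to silicon, and loss of the silyl group (as Me3SiCl) restores the alkene. The closest known reaction type is the acetal-initiated, vinylsilane-terminated (ipso-desilylative) cyclisation to alkylidene oxacycles, a silyl-modified Prins reaction. The tetrahydrofuran closes in a five-membered mode that is endo for the O1=C5 cation and exo for the C4=C7′ alkene. No stereocentre is created: C2 (R) and C3 (S) are carried through unchanged, and the E alkene follows from retention, because the C4–Si bond turns by the shorter path into the empty C7′ orbital so that C5 takes the place of silicon, cis to H-7′. The step needs acetal ionisation to outrun three things: heterolysis of the electron-rich benzylic C2–O1 bond, capture of the cation by O9, and protodesilylation; chelation of tin away from O1, the bulky weakly basic TBS ether on O9, −78 °C and the hindered pyridine buffer are there to secure this.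

Step 12
Reactants: 18 4-hydroxybenzoic acid
Product: 20 4-[(tert-butyldimethylsilyl)oxy]benzoic acid, via silyl ester 19 (not isolated)
Conditions: TBSCl (2.3 equiv), imidazole, DMF, rt; then AcOH/THF/H2O, rt
Reagents that add atoms: tert-butyldimethylsilyl chloride, CC(C)(C)[Si](C)(C)Cl
Why: Silylation of both acidic hydroxyls followed by selective hydrolysis of the silyl ester, which is far more labile to aqueous acid than the aryl silyl ether.

Step 13
Reactants: 17 tert-butyl{[(2R,3S,4E)-2-Ar-4-[(Ar)methylidene]oxolan-3-yl]methoxy}dimethylsilane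
Product: 21 [(2R,3S,4E)-2-Ar-4-[(Ar)methylidene]oxolan-3-yl]methanol
Conditions: PPTS (0.3 equiv), MeOH/CH2Cl2, rt
Reagents that add atoms: none
Why: Acid-catalysed methanolysis (chemoselective desilylation): a primary alkyl TBS ether is cleaved by PPTS/MeOH much faster than hindered aryl TIPS ethers, and the weak acid should not ionise the benzylic C2–O1 bond.

Step 14
Reactants: 21 [(2R,3S,4E)-2-Ar-4-[(Ar)methylidene]oxolan-3-yl]methanol; 20 4-[(tert-butyldimethylsilyl)oxy]benzoic acid
Product: 22 [(2R,3S,4E)-2-Ar-4-[(Ar)methylidene]oxolan-3-yl]methyl 4-[(tert-butyldimethylsilyl)oxy]benzoate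
Conditions: EDC·HCl, DMAP, CH2Cl2, rt
Reagents that add atoms: none
Why: Steglich esterification (carbodiimide/DMAP) of the unhindered primary C9 alcohol with the protected acid; no other nucleophile is free.

Step 15
Reactants: 22 [(2R,3S,4E)-2-Ar-4-[(Ar)methylidene]oxolan-3-yl]methyl 4-[(tert-butyldimethylsilyl)oxy]benzoate
Product: 23 agastenol, [(2R,3S,4E)-2-(4-hydroxy-3-methoxyphenyl)-4-[(4-hydroxy-3-methoxyphenyl)methylidene]oxolan-3-yl]methyl 4-hydroxybenzoate
Conditions: TBAF (3.5 equiv), AcOH (3.5 equiv), THF, 0 °C → rt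
Reagents that add atoms: none
Why: Fluoride-induced cleavage of the three aryl silyl ethers (Si–F bond formation), buffered with acetic acid so that the phenoxides are protonated and the benzoate ester and the E alkene stay untouched.

Compound list
1 | vanillin | COc1cc(C=O)ccc1O | starting material
2 | 3-methoxy-4-[(triisopropylsilyl)oxy]benzaldehyde | COc1cc(C=O)ccc1O[Si](C(C)C)(C(C)C)C(C)C | intermediate
3 | [4-(2,2-dibromoethenyl)-2-methoxyphenoxy]tri(propan-2-yl)silane | COc1cc(C=C(Br)Br)ccc1O[Si](C(C)C)(C(C)C)C(C)C | intermediate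
4 | (tert-butyldimethylsilyloxy)acetaldehyde | CC(C)(C)[Si](C)(C)OCC=O | starting material
5 | lithium {3-methoxy-4-[(triisopropylsilyl)oxy]phenyl}acetylide | COc1cc(C#C[Li])ccc1O[Si](C(C)C)(C(C)C)C(C)C | intermediate
6 | rac-1-[(tert-butyldimethylsilyl)oxy]-4-{3-methoxy-4-[(triisopropylsilyl)oxy]phenyl}but-3-yn-2-ol | COc1cc(C#CC(O)CO[Si](C)(C)C(C)(C)C)ccc1O[Si](C(C)C)(C(C)C)C(C)C | intermediate
7 | 1-[(tert-butyldimethylsilyl)oxy]-4-{3-methoxy-4-[(triisopropylsilyl)oxy]phenyl}but-3-yn-2-one | COc1cc(C#CC(=O)CO[Si](C)(C)C(C)(C)C)ccc1O[Si](C(C)C)(C(C)C)C(C)C | intermediate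
8 | (2R)-1-[(tert-butyldimethylsilyl)oxy]-4-{3-methoxy-4-[(triisopropylsilyl)oxy]phenyl}but-3-yn-2-ol | COc1cc(C#C[C@@H](O)CO[Si](C)(C)C(C)(C)C)ccc1O[Si](C(C)C)(C(C)C)C(C)C | intermediate
9 | (2R)-1-[(tert-butyldimethylsilyl)oxy]-4-{3-methoxy-4-[(triisopropylsilyl)oxy]phenyl}but-3-yn-2-yl methanesulfonate | COc1cc(C#C[C@@H](OS(C)(=O)=O)CO[Si](C)(C)C(C)(C)C)ccc1O[Si](C(C)C)(C(C)C)C(C)C | intermediate
10 | (M)-{4-[(tert-butyldimethylsilyl)oxy]-1-{3-methoxy-4-[(triisopropylsilyl)oxy]phenyl}buta-1,2-dien-1-yl}(ethyl)zinc, zinc on the face anti to the departed mesylate | [H]C(CO[Si](C)(C)C(C)(C)C)=[C@]=C([Zn]CC)c1ccc(O[Si](C(C)C)(C(C)C)C(C)C)c(OC)c1 | intermediate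
11 | (1R,2S)-2-{[(tert-butyldimethylsilyl)oxy]methyl}-1,4-bis{3-methoxy-4-[(triisopropylsilyl)oxy]phenyl}but-3-yn-1-ol | O[C@@H](c1ccc(O[Si](C(C)C)(C(C)C)C(C)C)c(OC)c1)[C@@H](C#Cc1ccc(O[Si](C(C)C)(C(C)C)C(C)C)c(OC)c1)CO[Si](C)(C)C(C)(C)C | intermediate
12 | O-dimethylsilyl (Si–H) ether of 11, (1R,2S) | C[SiH](C)O[C@@H](c1ccc(O[Si](C(C)C)(C(C)C)C(C)C)c(OC)c1)[C@@H](C#Cc1ccc(O[Si](C(C)C)(C(C)C)C(C)C)c(OC)c1)CO[Si](C)(C)C(C)(C)C | intermediate
13 | (3E,4S,5R)-4-{[(tert-butyldimethylsilyl)oxy]methyl}-2,2-dimethyl-5-{3-methoxy-4-[(triisopropylsilyl)oxy]phenyl}-3-({3-methoxy-4-[(triisopropylsilyl)oxy]phenyl}methylidene)-1,2-oxasilolane | C[Si]1(C)O[C@@H](c2ccc(O[Si](C(C)C)(C(C)C)C(C)C)c(OC)c2)[C@H](CO[Si](C)(C)C(C)(C)C)/C1=C\c1ccc(O[Si](C(C)C)(C(C)C)C(C)C)c(OC)c1 | intermediate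
14 | (1R,2S,3E)-2-{[(tert-butyldimethylsilyl)oxy]methyl}-1,4-bis{3-methoxy-4-[(triisopropylsilyl)oxy]phenyl}-3-(trimethylsilyl)but-3-en-1-ol | O[C@@H](c1ccc(O[Si](C(C)C)(C(C)C)C(C)C)c(OC)c1)[C@@H](/C([Si](C)(C)C)=C\c1ccc(O[Si](C(C)C)(C(C)C)C(C)C)c(OC)c1)CO[Si](C)(C)C(C)(C)C | intermediate
15 | MEM ether of 14, (1R,2S,3E); key-step precursor | COCCOCO[C@@H](c1ccc(O[Si](C(C)C)(C(C)C)C(C)C)c(OC)c1)[C@@H](/C([Si](C)(C)C)=C\c1ccc(O[Si](C(C)C)(C(C)C)C(C)C)c(OC)c1)CO[Si](C)(C)C(C)(C)C | intermediate
16 | O1=C5H2 oxocarbenium ion derived from 15 | C=[O+][C@@H](c1ccc(O[Si](C(C)C)(C(C)C)C(C)C)c(OC)c1)[C@@H](/C([Si](C)(C)C)=C\c1ccc(O[Si](C(C)C)(C(C)C)C(C)C)c(OC)c1)CO[Si](C)(C)C(C)(C)C | intermediate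
17 | tert-butyl{[(2R,3S,4E)-2-{3-methoxy-4-[(triisopropylsilyl)oxy]phenyl}-4-({3-methoxy-4-[(triisopropylsilyl)oxy]phenyl}methylidene)oxolan-3-yl]methoxy}dimethylsilane; key-step product | COc1cc(/C=C2/CO[C@@H](c3ccc(O[Si](C(C)C)(C(C)C)C(C)C)c(OC)c3)[C@@H]2CO[Si](C)(C)C(C)(C)C)ccc1O[Si](C(C)C)(C(C)C)C(C)C | intermediate
18 | 4-hydroxybenzoic acid | O=C(O)c1ccc(O)cc1 | starting material
19 | tert-butyldimethylsilyl 4-[(tert-butyldimethylsilyl)oxy]benzoate | CC(C)(C)[Si](C)(C)OC(=O)c1ccc(O[Si](C)(C)C(C)(C)C)cc1 | intermediate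
20 | 4-[(tert-butyldimethylsilyl)oxy]benzoic acid | O=C(O)c1ccc(O[Si](C)(C)C(C)(C)C)cc1 | intermediate
21 | [(2R,3S,4E)-2-{3-methoxy-4-[(triisopropylsilyl)oxy]phenyl}-4-({3-methoxy-4-[(triisopropylsilyl)oxy]phenyl}methylidene)oxolan-3-yl]methanol | COc1cc(/C=C2/CO[C@@H](c3ccc(O[Si](C(C)C)(C(C)C)C(C)C)c(OC)c3)[C@@H]2CO)ccc1O[Si](C(C)C)(C(C)C)C(C)C | intermediate
22 | [(2R,3S,4E)-2-{3-methoxy-4-[(triisopropylsilyl)oxy]phenyl}-4-({3-methoxy-4-[(triisopropylsilyl)oxy]phenyl}methylidene)oxolan-3-yl]methyl 4-[(tert-butyldimethylsilyl)oxy]benzoate | COc1cc(/C=C2/CO[C@@H](c3ccc(O[Si](C(C)C)(C(C)C)C(C)C)c(OC)c3)[C@@H]2COC(=O)c2ccc(O[Si](C)(C)C(C)(C)C)cc2)ccc1O[Si](C(C)C)(C(C)C)C(C)C | intermediate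
23 | agastenol, [(2R,3S,4E)-2-(4-hydroxy-3-methoxyphenyl)-4-[(4-hydroxy-3-methoxyphenyl)methylidene]oxolan-3-yl]methyl 4-hydroxybenzoate | COc1cc(/C=C2/CO[C@@H](c3ccc(O)c(OC)c3)[C@@H]2COC(=O)c2ccc(O)cc2)ccc1O | target

Total step count: 15. Longest linear sequence: 14 steps (steps 1–11 and 13–15, from vanillin); step 12 is a one-step side branch.

Steps most likely to fail, with fallbacks

1. Step 11 (key cyclisation).
- What may go wrong: heterolysis of the benzylic C2–O1 bond instead of the acetal; trapping of the oxocarbenium ion by O9; protodesilylation of the vinylsilane; loss of alkene geometry by rotation in the long-lived benzylic β-silyl cation.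
- Fallback: the ring is closed at O1–C5 by etherification instead. Setting out from alcohol 14, iododesilylation with retention (NIS, HFIP, 0 °C) should give the (1R,2S,3E)-vinyl iodide F1. Stille coupling of F1 with (tributylstannyl)methanol (Pd(PPh3)4, dioxane, 90 °C) should install C5 as a hydroxymethyl group with retention, giving the allylic diol F2. Mitsunobu cyclodehydration (PPh3, DIAD, THF, 0 °C) should activate the unhindered primary allylic hydroxyl, so that O1 displaces at C5 without touching C2. The fallback rejoins the route at 17.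

2. Step 7 (allenylzinc addition).
- What may go wrong: erosion of enantiomeric purity by racemisation of the aryl-substituted allenylzinc before the sluggish electron-rich aldehyde traps it; poor anti/syn facial selectivity with an aromatic aldehyde; solvolytic loss of the labile mesylate.
- Fallback: an isolable, configurationally stable allenylboron reagent replaces the transient zinc species. Setting out from alcohol 8, acylation (ClCO2Me, pyridine, CH2Cl2) gives the (2R)-methyl carbonate F3. Copper-catalysed anti SN2′ borylation (CuOt-Bu, Xantphos, B2pin2, THF) should give the (P)-allenylboronate F4 with chirality transfer. F4 is then heated with aldehyde 2 in toluene, with diphenyl phosphate as catalyst if needed, and should add through a closed six-membered transition state to give the same anti adduct. The fallback rejoins at 11.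

3. Step 13 (selective removal of the C9 silyl ether).
- What may go wrong: partial loss of the aryl silyl ethers, or acid-promoted opening and epimerisation at the benzylic C2–O1 bond during methanolysis.
- Fallback: no selective deprotection is attempted. Setting out from 17, all three silyl ethers are removed with TBAF/AcOH in THF to give the triol F5. The primary C9 alcohol of F5 is then esterified chemoselectively with unprotected 4-hydroxybenzoic acid 18 under Mitsunobu conditions (PPh3, DIAD, THF, 0 °C); only the carboxylic acid is acidic enough to act as the pronucleophile, so the phenols should stay free. The fallback arrives directly at 23.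

Further compounds
F1 | step 11 | (1R,2S,3E)-2-{[(tert-butyldimethylsilyl)oxy]methyl}-3-iodo-1,4-bis{3-methoxy-4-[(triisopropylsilyl)oxy]phenyl}but-3-en-1-ol | O[C@@H](c1ccc(O[Si](C(C)C)(C(C)C)C(C)C)c(OC)c1)[C@@H](/C(I)=C\c1ccc(O[Si](C(C)C)(C(C)C)C(C)C)c(OC)c1)CO[Si](C)(C)C(C)(C)C
F2 | step 11 | (1R,2S,3E)-2-{[(tert-butyldimethylsilyl)oxy]methyl}-3-(hydroxymethyl)-1,4-bis{3-methoxy-4-[(triisopropylsilyl)oxy]phenyl}but-3-en-1-ol | O[C@@H](c1ccc(O[Si](C(C)C)(C(C)C)C(C)C)c(OC)c1)[C@@H](/C(CO)=C\c1ccc(O[Si](C(C)C)(C(C)C)C(C)C)c(OC)c1)CO[Si](C)(C)C(C)(C)C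
F3 | step 7 | (2R)-1-[(tert-butyldimethylsilyl)oxy]-4-{3-methoxy-4-[(triisopropylsilyl)oxy]phenyl}but-3-yn-2-yl methyl carbonate | COc1cc(C#C[C@@H](OC(=O)OC)CO[Si](C)(C)C(C)(C)C)ccc1O[Si](C(C)C)(C(C)C)C(C)C
F4 | step 7 | (P)-2-{4-[(tert-butyldimethylsilyl)oxy]-1-{3-methoxy-4-[(triisopropylsilyl)oxy]phenyl}buta-1,2-dien-1-yl}-4,4,5,5-tetramethyl-1,3,2-dioxaborolane | [H]C(CO[Si](C)(C)C(C)(C)C)=[C@]=C(B1OC(C)(C)C(C)(C)O1)c1ccc(O[Si](C(C)C)(C(C)C)C(C)C)c(OC)c1
F5 | step 13 | 4-{(2R,3S,4E)-4-[(4-hydroxy-3-methoxyphenyl)methylidene]-3-(hydroxymethyl)oxolan-2-yl}-2-methoxyphenol | COc1cc(/C=C2/CO[C@@H](c3ccc(O)c(OC)c3)[C@@H]2CO)ccc1O
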